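**Plan**

- Retrosynthesis: the three O–benzyl bonds are cut first, then the aryl C–O bond that carries the sulfate on ring B, then the O–CH2OMe bond, then O1–C2 of ring C, then the C2–C3 bond (aldol), back to an acetophenone and a benzaldehyde.
- Forward: rings A and B come from arenes 1 and 4 and are joined by Claisen–Schmidt condensation (C2–C3). Ring C is closed by oxidative cyclization (O1–C2). Only then is the last oxygen of ring B introduced, already sulfated.
- Enabling feature: in ring B the sulfated oxygen on C3' is ortho to the C4' hydroxyl, whose para carbon C1' carries ring C and whose other ortho carbon C5' carries oxygen. A 4'-phenoxide with one ortho position capped as a benzyl ether therefore has a single free ortho carbon, where peroxodisulfate delivers O–SO3–.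
- Stereochemistry: the target has no stereocenter. The E double bond of the chalcone is set thermodynamically and vanishes on cyclization; the aldol, flavanone and dienone intermediates are racemic and transient.

Key step: step 7

Remark: sulfate monoesters are drawn as hydrogen sulfates, as in the target formula; in the flask and on isolation they would be potassium salts, and the protonation state of the final sample is a matter of ion exchange during purification.

**Step 1**
Reactants: 1 2',4',6'-trihydroxyacetophenone; 2 benzyl bromide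
Product: 3 1-[2,4-bis(benzyloxy)-6-hydroxyphenyl]ethanone
Conditions: BnBr (2.1 equiv), K2CO3 (2.2 equiv), DMF, 0 °C → rt
Reagents that add atoms: benzyl bromide 2, BrCc1ccccc1
Why: Williamson etherification in which two phenoxides are alkylated while the last hydroxyl, hydrogen-bonded to the acetyl carbonyl, is the least acidic and should stay free, as is usual for phloroacetophenone.

**Step 2**
Reactants: 4 3,4-dihydroxybenzaldehyde; 5 chloromethyl methyl ether
Product: 6 3-hydroxy-4-(methoxymethoxy)benzaldehyde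
Conditions: MOMCl (1.05 equiv), K2CO3 (1.1 equiv), acetone, 0 °C → rt
Reagents that add atoms: chloromethyl methyl ether 5, COCCl
Why: regioselective Williamson-type O-alkylation, because the 4-hydroxyl para to the formyl group is the more acidic one and one equivalent of weak base should form only its phenoxide.

**Step 3**
Reactants: 6 3-hydroxy-4-(methoxymethoxy)benzaldehyde; 2 benzyl bromide
Product: 7 3-(benzyloxy)-4-(methoxymethoxy)benzaldehyde
Conditions: BnBr (1.2 equiv), K2CO3, DMF, rt → 50 °C
Reagents that add atoms: benzyl bromide 2, BrCc1ccccc1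
Why: Williamson etherification of the one remaining phenol, with the acetal and the aldehyde inert to carbonate.

**Step 4**
Reactants: 3 1-[2,4-bis(benzyloxy)-6-hydroxyphenyl]ethanone; 7 3-(benzyloxy)-4-(methoxymethoxy)benzaldehyde
Product: 9 (E)-1-[2,4-bis(benzyloxy)-6-hydroxyphenyl]-3-[3-(benzyloxy)-4-(methoxymethoxy)phenyl]prop-2-en-1-one, via aldol adduct 8 (not isolated)
Conditions: KOH (50% aq.), EtOH/THF, rt, 36–48 h
Reagents that add atoms: none
Why: Claisen–Schmidt condensation of a methyl ketone with a non-enolizable aldehyde, in which the aldol adduct loses water by E1cB elimination to the conjugated E-enone; benzyl and methoxymethyl ethers are stable to alkali.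

**Step 5**
Reactants: 9 (E)-1-[2,4-bis(benzyloxy)-6-hydroxyphenyl]-3-[3-(benzyloxy)-4-(methoxymethoxy)phenyl]prop-2-en-1-one
Product: 11 5,7-bis(benzyloxy)-2-[3-(benzyloxy)-4-(methoxymethoxy)phenyl]chromen-4-one, via flavanone 10 (not isolated)
Conditions: I2 (0.1 equiv), DMSO, 120–130 °C; aq. Na2S2O3 work-up
Reagents that add atoms: none
Why: oxidative cyclization of a 2'-hydroxychalcone, by 6-endo oxa-Michael closure to the flavanone and iodine-mediated dehydrogenation with DMSO as terminal oxidant, a standard route to benzyl-protected flavones; any methoxymethyl group lost to the HI formed converges on compound 12 in step 6.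

**Step 6**
Reactants: 11 5,7-bis(benzyloxy)-2-[3-(benzyloxy)-4-(methoxymethoxy)phenyl]chromen-4-one
Product: 12 5,7-bis(benzyloxy)-2-[3-(benzyloxy)-4-hydroxyphenyl]chromen-4-one
Conditions: conc. HCl (few equiv), MeOH/THF, 50 °C
Reagents that add atoms: none
Why: acid-catalysed acetal exchange removes the methoxymethyl group, while aryl benzyl ethers should tolerate dilute acid at this temperature.

**Step 7**
Reactants: 12 5,7-bis(benzyloxy)-2-[3-(benzyloxy)-4-hydroxyphenyl]chromen-4-one; 13 potassium peroxodisulfate K2S2O8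
Product: 15 3-(benzyloxy)-5-[5,7-bis(benzyloxy)-4-oxochromen-2-yl]-2-hydroxyphenyl hydrogen sulfate, via cyclohexadienone sulfate 14 (not isolated)
Conditions: K2S2O8 (1.3 equiv, aq., slow addition), KOH (5 equiv), H2O/pyridine, 0 → 20 °C, dark; AcOH to pH 7, EtOAc wash, n-BuOH extraction or C18
Reagents that add atoms: potassium peroxodisulfate 13, [K+].[K+].[O-]S(=O)(=O)OOS(=O)(=O)[O-]
Why: The 4'-phenoxide of 12 attacks a peroxide oxygen of the peroxodisulfate dianion through C5', the only carbon ortho or para to the phenoxide oxygen that still bears hydrogen; sulfate leaves and cyclohexadienone 14 tautomerizes to aryl sulfate 15. This is the Elbs peroxodisulfate oxidation in its ortho mode, known for para-substituted phenols including electron-poor ones (4-nitrophenol gives 2-hydroxy-5-nitrophenyl sulfate), and aqueous pyridine–alkali is the medium in which hydroxyflavones are customarily oxidized by this reagent. No ring is closed and no stereocenter survives, since the sp3 carbon of 14 is rearomatized. The selectivity needed is site selectivity, secured by blocking: the para carbon C1' carries ring C, the second ortho carbon carries benzyloxy, and the benzyl ethers on ring A leave C6 and C8 without a free phenol to activate them. The usual acid hydrolysis is omitted and the work-up is held at pH 7 or above, so the alkali-stable sulfate monoester is isolated as such. Conversion in ortho Elbs oxidations is usually modest, so unchanged 12 would be recovered from the neutral extract and recycled; the product has no free ortho or para position and should not be oxidized further.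

**Step 8**
Reactants: 15 3-(benzyloxy)-5-[5,7-bis(benzyloxy)-4-oxochromen-2-yl]-2-hydroxyphenyl hydrogen sulfate
Product: 16 tricetin 3'-sulfate
Conditions: H2 (1 atm), 10% Pd/C, MeOH/THF/H2O, rt, neutral (potassium salt); Celite filtration, C18
Reagents that add atoms: none
Why: catalytic hydrogenolysis cleaves the three aryl benzyl ethers, while the aryl sulfate salt is inert and the conjugated C2=C3 bond of a flavone normally survives at atmospheric pressure if the reaction is stopped once debenzylation is complete.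

**Compound list**

1 | 2',4',6'-trihydroxyacetophenone | CC(=O)c1c(O)cc(O)cc1O | starting material
2 | benzyl bromide | BrCc1ccccc1 | starting material
3 | 1-[2,4-bis(benzyloxy)-6-hydroxyphenyl]ethanone | CC(=O)c1c(O)cc(OCc2ccccc2)cc1OCc1ccccc1 | intermediate
4 | 3,4-dihydroxybenzaldehyde | O=Cc1ccc(O)c(O)c1 | starting material
5 | chloromethyl methyl ether | COCCl | starting material
6 | 3-hydroxy-4-(methoxymethoxy)benzaldehyde | COCOc1ccc(C=O)cc1O | intermediate
7 | 3-(benzyloxy)-4-(methoxymethoxy)benzaldehyde | COCOc1ccc(C=O)cc1OCc1ccccc1 | intermediate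
8 | aldol adduct, racemic 1-[2,4-bis(benzyloxy)-6-hydroxyphenyl]-3-[3-(benzyloxy)-4-(methoxymethoxy)phenyl]-3-hydroxypropan-1-one | COCOc1ccc(C(O)CC(=O)c2c(O)cc(OCc3ccccc3)cc2OCc2ccccc2)cc1OCc1ccccc1 | intermediate
9 | (E)-1-[2,4-bis(benzyloxy)-6-hydroxyphenyl]-3-[3-(benzyloxy)-4-(methoxymethoxy)phenyl]prop-2-en-1-one | COCOc1ccc(/C=C/C(=O)c2c(O)cc(OCc3ccccc3)cc2OCc2ccccc2)cc1OCc1ccccc1 | intermediate
10 | flavanone, racemic 5,7-bis(benzyloxy)-2-[3-(benzyloxy)-4-(methoxymethoxy)phenyl]-2,3-dihydrochromen-4-one | COCOc1ccc(C2CC(=O)c3c(OCc4ccccc4)cc(OCc4ccccc4)cc3O2)cc1OCc1ccccc1 | intermediate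
11 | 5,7-bis(benzyloxy)-2-[3-(benzyloxy)-4-(methoxymethoxy)phenyl]chromen-4-one | COCOc1ccc(-c2cc(=O)c3c(OCc4ccccc4)cc(OCc4ccccc4)cc3o2)cc1OCc1ccccc1 | intermediate
12 | 5,7-bis(benzyloxy)-2-[3-(benzyloxy)-4-hydroxyphenyl]chromen-4-one | O=c1cc(-c2ccc(O)c(OCc3ccccc3)c2)oc2cc(OCc3ccccc3)cc(OCc3ccccc3)c12 | intermediate
13 | potassium peroxodisulfate K2S2O8 | [K+].[K+].[O-]S(=O)(=O)OOS(=O)(=O)[O-] | starting material
14 | cyclohexadienone sulfate, racemic 3-(benzyloxy)-5-[5,7-bis(benzyloxy)-4-oxochromen-2-yl]-2-oxocyclohexa-3,5-dien-1-yl hydrogen sulfate | O=C1C(OCc2ccccc2)=CC(c2cc(=O)c3c(OCc4ccccc4)cc(OCc4ccccc4)cc3o2)=CC1OS(=O)(=O)O | intermediate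
15 | 3-(benzyloxy)-5-[5,7-bis(benzyloxy)-4-oxochromen-2-yl]-2-hydroxyphenyl hydrogen sulfate | O=c1cc(-c2cc(OCc3ccccc3)c(O)c(OS(=O)(=O)O)c2)oc2cc(OCc3ccccc3)cc(OCc3ccccc3)c12 | intermediate
16 | tricetin 3'-sulfate | O=c1cc(-c2cc(O)c(O)c(OS(=O)(=O)O)c2)oc2cc(O)cc(O)c12 | target

**Step count**

Total: 8 steps. Longest linear sequence: 7 steps (4 → 6 → 7 → 9 → 11 → 12 → 15 → 16); step 1 is the side branch.

**Steps most likely to fail**

Step 7. The 4'-phenoxide is conjugated to the chromone carbonyl and may attack the peroxide too slowly at carbon, so that peroxodisulfate is spent on one-electron oxidation and tar formation, or the chromone may open in alkali. The fallback sets out from 12 and still uses the 4'-phenol to direct the new oxygen to the same carbon. Magnesium-mediated ortho-formylation (MgCl2, Et3N, paraformaldehyde, MeCN, reflux) should give 3-(benzyloxy)-5-[5,7-bis(benzyloxy)-4-oxochromen-2-yl]-2-hydroxybenzaldehyde F1. Benzylation with 2 (K2CO3, DMF) gives 2,3-bis(benzyloxy)-5-[5,7-bis(benzyloxy)-4-oxochromen-2-yl]benzaldehyde F2. Baeyer–Villiger oxidation with 3-chloroperbenzoic acid in CH2Cl2 gives 2,3-bis(benzyloxy)-5-[5,7-bis(benzyloxy)-4-oxochromen-2-yl]phenyl formate F3, which K2CO3 in MeOH converts to 5,7-bis(benzyloxy)-2-[3,4-bis(benzyloxy)-5-hydroxyphenyl]chromen-4-one F4. Its only free hydroxyl is sulfated with SO3·pyridine in pyridine to 2,3-bis(benzyloxy)-5-[5,7-bis(benzyloxy)-4-oxochromen-2-yl]phenyl hydrogen sulfate F5. Hydrogenolysis under the conditions of step 8 brings the route back at 16.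

Step 5. HI formed in hot DMSO may strip the 5-O-benzyl ether peri to the carbonyl, or the oxidation may stall at the flavanone. The fallback sets out from 7 and 3 and builds ring C without an oxidant. Pinnick oxidation of 7 (NaClO2, NaH2PO4, 2-methyl-2-butene, t-BuOH/H2O) gives 3-(benzyloxy)-4-(methoxymethoxy)benzoic acid F6. Esterification with 3 (EDC·HCl, DMAP, CH2Cl2) gives 2-acetyl-3,5-bis(benzyloxy)phenyl 3-(benzyloxy)-4-(methoxymethoxy)benzoate F7. Baker–Venkataraman rearrangement (KOH, pyridine, 50 °C) gives 1-[2,4-bis(benzyloxy)-6-hydroxyphenyl]-3-[3-(benzyloxy)-4-(methoxymethoxy)phenyl]propane-1,3-dione F8. HCl in MeOH/THF then effects cyclodehydration and removes the methoxymethyl group in the same pot, returning to the route at 12.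

Step 6. The acid needed to cleave the methoxymethyl ether of an electron-poor phenol may also remove the acid-sensitive 5-O-benzyl group, or the cleavage may remain incomplete under conditions mild enough to spare it. The fallback sets out from 4 and never installs the acetal. The dianion of 4 (NaH, 2.2 equiv, DMSO) is alkylated by one equivalent of 2 at the more nucleophilic 3-oxide to give 3-(benzyloxy)-4-hydroxybenzaldehyde F9. Claisen–Schmidt condensation with 3 under excess KOH in EtOH at 50 °C gives (E)-1-[2,4-bis(benzyloxy)-6-hydroxyphenyl]-3-[3-(benzyloxy)-4-hydroxyphenyl]prop-2-en-1-one F10. Cyclization with catalytic I2 in DMSO as in step 5 then returns directly to the route at 12.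

**Further compounds**

F1 | step 7 | 3-(benzyloxy)-5-[5,7-bis(benzyloxy)-4-oxochromen-2-yl]-2-hydroxybenzaldehyde | O=Cc1cc(-c2cc(=O)c3c(OCc4ccccc4)cc(OCc4ccccc4)cc3o2)cc(OCc2ccccc2)c1O
F2 | step 7 | 2,3-bis(benzyloxy)-5-[5,7-bis(benzyloxy)-4-oxochromen-2-yl]benzaldehyde | O=Cc1cc(-c2cc(=O)c3c(OCc4ccccc4)cc(OCc4ccccc4)cc3o2)cc(OCc2ccccc2)c1OCc1ccccc1
F3 | step 7 | 2,3-bis(benzyloxy)-5-[5,7-bis(benzyloxy)-4-oxochromen-2-yl]phenyl formate | O=COc1cc(-c2cc(=O)c3c(OCc4ccccc4)cc(OCc4ccccc4)cc3o2)cc(OCc2ccccc2)c1OCc1ccccc1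
F4 | step 7 | 5,7-bis(benzyloxy)-2-[3,4-bis(benzyloxy)-5-hydroxyphenyl]chromen-4-one | Oc1cc(-c2cc(=O)c3c(OCc4ccccc4)cc(OCc4ccccc4)cc3o2)cc(OCc2ccccc2)c1OCc1ccccc1
F5 | step 7 | 2,3-bis(benzyloxy)-5-[5,7-bis(benzyloxy)-4-oxochromen-2-yl]phenyl hydrogen sulfate | OS(=O)(=O)Oc1cc(-c2cc(=O)c3c(OCc4ccccc4)cc(OCc4ccccc4)cc3o2)cc(OCc2ccccc2)c1OCc1ccccc1
F6 | step 5 | 3-(benzyloxy)-4-(methoxymethoxy)benzoic acid | COCOc1ccc(C(=O)O)cc1OCc1ccccc1
F7 | step 5 | 2-acetyl-3,5-bis(benzyloxy)phenyl 3-(benzyloxy)-4-(methoxymethoxy)benzoate | CC(=O)c1c(OC(=O)c2ccc(OCOC)c(OCc3ccccc3)c2)cc(OCc2ccccc2)cc1OCc1ccccc1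
F8 | step 5 | 1-[2,4-bis(benzyloxy)-6-hydroxyphenyl]-3-[3-(benzyloxy)-4-(methoxymethoxy)phenyl]propane-1,3-dione | O=C(CC(=O)c1ccc(OCOC)c(OCc2ccccc2)c1)c1c(O)cc(OCc2ccccc2)cc1OCc1ccccc1
F9 | step 6 | 3-(benzyloxy)-4-hydroxybenzaldehyde | O=Cc1ccc(O)c(OCc2ccccc2)c1
F10 | step 6 | (E)-1-[2,4-bis(benzyloxy)-6-hydroxyphenyl]-3-[3-(benzyloxy)-4-hydroxyphenyl]prop-2-en-1-one | O=C(/C=C/c1ccc(O)c(OCc2ccccc2)c1)c1c(O)cc(OCc2ccccc2)cc1OCc1ccccc1
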